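**Strategy.** The dihydrobenzofuran is cut at C3a–C7a and C6–C7. In ring C the C7 oxygen sits next to the fusion carbon C7a, which holds O1; this 1,2-dioxygen pattern is what a furan tied through C3–C2–O1 to a terminal ynol ether leaves when it is cycloisomerised to a phenol. One gold-catalysed operation thus closes the dihydrofuran and ring C and turns the furan oxygen into the C7 hydroxyl, while C2 and C3, set earlier by an anti-aldol, pass through untouched. The precursor is the ethynyl ether of an anti 1-aryl-2-(4-alkylfuran-2-yl)propane-1,3-diol monosilyl ether; its ring B oxygen carries a 2-(benzyloxy)ethyl group, the latent C8–C9 of the erythro arm.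

Key step: step 10

Assumption: in the magnesium chloride anti-aldol the enolate is taken to react in its chelated form, with face selection as in enolate alkylations, so the (R)-auxiliary is assigned to the (2R,3R) adduct.

Step 1
Reactants: 1 4-bromofuran-2-carbaldehyde
Product: 3 2-(4-bromofuran-2-yl)acetonitrile, via N-formyl tosylenamine 2 (not isolated)
Conditions: TosMIC, t-BuOK, DME, −50 °C; then MeOH, reflux
Reagents that add atoms: tosylmethyl isocyanide, Cc1ccc(cc1)S(=O)(=O)C[N+]#[C-]
Why: Van Leusen reductive cyanation: the TosMIC anion adds to the aldehyde, base opens the adduct to the N-formyl tosylenamine, and methanolysis expels methyl formate and sulfinate to leave the one-carbon homologated nitrile, the aprotic low-temperature first stage keeping oxazole formation out.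

Step 2
Reactants: 3 2-(4-bromofuran-2-yl)acetonitrile
Product: 4 2-(4-bromofuran-2-yl)acetic acid
Conditions: NaOH, EtOH/H2O, 80 °C; then HCl (aq), 0 °C
Reagents that add atoms: sodium hydroxide, [Na+].[OH-]; water, O
Why: Base hydrolysis of the nitrile, chosen because the bromofuran tolerates hot hydroxide far better than hot mineral acid; cold acidification frees the acid.

Step 3
Reactants: 4 2-(4-bromofuran-2-yl)acetic acid; 5 (R)-4-benzyloxazolidin-2-one
Product: 7 (R)-4-benzyl-3-[2-(4-bromofuran-2-yl)acetyl]oxazolidin-2-one, via pivalic mixed anhydride 6 (not isolated)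
Conditions: PivCl, Et3N, THF, −20 °C; then LiCl, 5, −20 °C → rt
Reagents that add atoms: none
Why: N-acylation of the oxazolidinone through the pivalic mixed anhydride under LiCl/Et3N activation, which avoids strong base at the acidic furylacetyl methylene.

Step 4
Reactants: 8 syringaldehyde; 9 benzyl 2-bromoethyl ether
Product: 10 4-[2-(benzyloxy)ethoxy]-3,5-dimethoxybenzaldehyde
Conditions: K2CO3, DMF, 80 °C
Reagents that add atoms: none
Why: Williamson ether synthesis on the phenoxide; the 2-(benzyloxy)ethyl group is inert to base, hydride, organolithium and gold and later supplies C8 and C9 of the arm, so ring B never has to appear as a free phenol.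

Step 5
Reactants: 7 furylacetyl imide; 10 ring B aldehyde
Product: 11 (2R,3R) anti-aldol adduct as its trimethylsilyl ether
Conditions: MgCl2 (20 mol%), Et3N, TMSCl, EtOAc, rt
Reagents that add atoms: chlorotrimethylsilane, C[Si](C)(C)Cl
Why: Evans magnesium halide-catalysed direct anti-aldol: soft enolisation gives the chelated (Z)-magnesium enolate, the non-enolisable aldehyde adds to the enolate face away from the benzyl group (setting C2) through a boat-like transition state (setting C3 anti), and silylation of the aldolate makes the addition irreversible, so the (R)-auxiliary should give the (2R,3R) adduct.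

Step 6
Reactants: 11 silylated anti-aldol adduct
Product: 13 (1R,2R)-1-aryl-2-(4-bromofuran-2-yl)propane-1,3-diol, via TMS ether alcohol 12 (not isolated)
Conditions: LiBH4, H2O (1 equiv), Et2O/THF, 0 °C; then K2CO3 (cat.), MeOH, rt
Reagents that add atoms: none
Why: Reductive removal of the auxiliary with LiBH4 while the carbinol is still silylated, which excludes retro-aldol cleavage; mild methanolysis then frees the secondary hydroxyl and neither stereocentre is touched.

Step 7
Reactants: 13 anti diol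
Product: 14 primary triisopropylsilyl ether of 13
Conditions: TIPSCl, imidazole, DMF, 0 °C
Reagents that add atoms: triisopropylsilyl chloride, CC(C)[Si](Cl)(C(C)C)C(C)C
Why: Selective silylation of the primary hydroxyl with a bulky chloride; TIPS is taken because it should not migrate to the neighbouring alkoxide under KH in step 9.

Step 8
Reactants: 14 bromofuran; 15 allyl tert-butyldimethylsilyl ether
Product: 16 furan bearing the 3-(tert-butyldimethylsilyloxy)propyl chain at C4
Conditions: 15, 9-BBN, THF, rt; then 14, Pd(dppf)Cl2 (5 mol%), K3PO4 (aq), DMF, 60 °C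
Reagents that add atoms: none
Why: B-alkyl Suzuki–Miyaura coupling: 9-BBN hydroborates the allyl ether at its terminus and the alkylborane couples with the bromofuran through zerovalent palladium, so the protected three-carbon chain is in place before any organolithium is used.

Step 9
Reactants: 16 secondary alcohol; 17 trichloroethylene
Product: 19 ethynyl ether of 16, via dichlorovinyl ether 18 (not isolated)
Conditions: KH, THF, 0 °C; 17, −50 °C → rt; then n-BuLi (2.5 equiv), −78 → −40 °C; MeOH, −78 °C; used at once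
Reagents that add atoms: none
Why: Trichloroethylene route to ynol ethers: the potassium alkoxide adds to dichloroacetylene formed in situ, n-BuLi then eliminates HCl and exchanges the remaining chlorine, and protonation of the lithium acetylide gives the terminal ethynyl ether with the carbinol C–O bond, and so its configuration, untouched.

Step 10
Reactants: 19 ethynyl ether
Product: 20 cis-(2R,3R)-2-aryl-3-(silyloxymethyl)-2,3-dihydrobenzofuran-7-ol
Conditions: Ph3PAuNTf2 (3 mol%), CH2Cl2, 4 Å MS, 0 °C → rt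
Reagents that add atoms: none
Why: Monovalent gold binds the terminal ynol ether, whose oxygen makes the O-bearing alkyne carbon the electrophilic one; the tethered furan attacks it through its ipso carbon in a 5-exo-dig closure that forms C3a–C7a and the dihydrofuran ring and leaves a cyclopropyl gold carbene. The furan C–O bond then opens to a (Z)-dienal carrying a vinyl gold carbene, the aldehyde oxygen adds to the carbene carbon to give an oxepine, and 6π electrocyclic closure of the oxepine to the arene oxide forms C6–C7 and ring C. The arene oxide opens towards the cation stabilised by O1 on C7a, so the former furan oxygen ends as the C7 hydroxyl and the former furan C4 substituent lies on C5. The closest known reaction is the gold-catalysed furan–yne phenol synthesis (Hashmi phenol synthesis), which turns 2-(2-furyl)ethyl ethynyl ethers into 2,3-dihydrobenzofuran-7-ols. No stereocentre is made or broken, so the cis (2R,3R) relation is simply that of the anti precursor. The step needs cyclisation to outrun hydration of the ynol ether and ionisation of the benzylic C2–O bond, which the five-membered intramolecular closure onto an electron-rich dialkylfuran, a preformed silver-free and acid-free catalyst, dry solvent and low temperature should secure.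

Step 11
Reactants: 20 C7 phenol
Product: 21 7-methyl ether of 20
Conditions: MeI, K2CO3, acetone, rt
Reagents that add atoms: iodomethane, CI
Why: Williamson methylation of the C7 phenoxide, the only acidic hydroxyl in 20.

Step 12
Reactants: 21 benzyl ether
Product: 22 ring B 2-hydroxyethyl ether
Conditions: H2 (1 atm), 10% Pd/C, EtOAc, rt, stopped at one equivalent
Reagents that add atoms: none
Why: Hydrogenolysis of the benzyl alkyl ether over Pd/C under neutral conditions, stopped early so that the ring C2–O1 benzylic bond and the silyl ethers remain.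

Step 13
Reactants: 22 primary alcohol
Product: 23 ring B aryloxyacetic acid
Conditions: TEMPO (cat.), PhI(OAc)2, MeCN/H2O, rt
Reagents that add atoms: water, O
Why: TEMPO/PhI(OAc)2 oxidation of the primary alcohol through the aldehyde hydrate to the acid under near-neutral conditions; ring B thus reaches the arm precursor without a free phenol, which would open a quinone methide path to C2 epimerisation.

Step 14
Reactants: 23 aryloxyacetic acid; 5 (R)-4-benzyloxazolidin-2-one
Product: 25 (R)-aryloxyacetyl imide, via pivalic mixed anhydride 24 (not isolated)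
Conditions: PivCl, Et3N, THF, −20 °C; then LiCl, 5, −20 °C → rt
Reagents that add atoms: none
Why: Mixed-anhydride N-acylation as in step 3; aryloxyacetyl oxazolidinones are standard substrates for the boron aldol that follows.

Step 15
Reactants: 26 vanillin
Product: 27 3-methoxy-4-(triisopropylsilyloxy)benzaldehyde
Conditions: TIPSCl, imidazole, DMF, rt
Reagents that add atoms: triisopropylsilyl chloride, CC(C)[Si](Cl)(C(C)C)C(C)C
Why: Silylation of the phenol; the aryl TIPS ether withstands the borohydride, Mitsunobu and brief carbonate steps and falls to fluoride at the end.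

Step 16
Reactants: 25 aryloxyacetyl imide; 27 protected vanillin
Product: 28 (2R,3S) syn-aldol adduct
Conditions: Bu2BOTf, i-Pr2NEt, CH2Cl2, −78 → 0 °C; 27, −78 → 0 °C; then pH 7 buffer, MeOH, H2O2, 0 °C
Reagents that add atoms: none
Why: Evans boron aldol: the (Z)-dibutylboron enolate adds through a chair Zimmerman–Traxler transition state on the face set by the dipole-opposed (R)-auxiliary, giving the syn adduct in which C8 already has the target configuration and C7 is epimeric.

Step 17
Reactants: 28 syn-aldol adduct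
Product: 29 threo (7S,8S) 1,3-diol
Conditions: NaBH4, THF/H2O (4:1), 0 °C → rt
Reagents that add atoms: none
Why: Hydroxyl-assisted reductive cleavage of the imide with NaBH4 gives the threo 1,3-diol and returns the auxiliary without touching C7 or C8.

Step 18
Reactants: 29 threo diol
Product: 30 threo 9-O-tert-butyldimethylsilyl ether
Conditions: TBSCl, imidazole, CH2Cl2, 0 °C
Reagents that add atoms: tert-butyldimethylsilyl chloride, CC(C)(C)[Si](C)(C)Cl
Why: Selective silylation of the primary hydroxyl, which leaves only the benzylic carbinol open for inversion and keeps an acyl group at C9 from taking part as a neighbouring group.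

Step 19
Reactants: 30 threo benzylic alcohol
Product: 31 erythro (7R,8S) chloroacetate
Conditions: ClCH2CO2H, PPh3, DIAD, toluene, 0 °C → rt
Reagents that add atoms: chloroacetic acid, OC(=O)CCl
Why: Mitsunobu reaction: the carbinol is activated as its oxyphosphonium and displaced by chloroacetate with inversion, turning the threo into the erythro series, a known way from syn-aldol-derived arylglycerol aryl ethers to their erythro isomers.

Step 20
Reactants: 31 erythro chloroacetate
Product: 33 target CNP0301567.1, via erythro carbinol 32 (not isolated)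
Conditions: K2CO3 (cat.), MeOH, 0 °C, 15 min; then AcOH, TBAF, THF, rt → 40 °C
Reagents that add atoms: none
Why: Brief carbonate methanolysis removes the labile chloroacetate while the aryl silyl ether is still in place, so no phenoxide can expel a benzylic ester, and buffered fluoride then cleaves the four silyl ethers; no stereocentre is involved.

**Compound list**
In the names, ArB = 4-[2-(benzyloxy)ethoxy]-3,5-dimethoxyphenyl and DHB = (2R,3R)-5-[3-(tert-butyldimethylsilyloxy)propyl]-7-methoxy-3-[(triisopropylsilyloxy)methyl]-2,3-dihydrobenzofuran-2-yl (2,3-cis).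

1 | 4-bromofuran-2-carbaldehyde | O=Cc1cc(Br)co1 | starting material
2 | N-[2-(4-bromofuran-2-yl)-1-(4-methylphenylsulfonyl)ethenyl]formamide | O=CNC(=Cc1cc(Br)co1)S(=O)(=O)c1ccc(C)cc1 | intermediate (not isolated)
3 | 2-(4-bromofuran-2-yl)acetonitrile | N#CCc1cc(Br)co1 | intermediate
4 | 2-(4-bromofuran-2-yl)acetic acid | OC(=O)Cc1cc(Br)co1 | intermediate
5 | (R)-4-benzyloxazolidin-2-one | O=C1N[C@H](Cc2ccccc2)CO1 | starting material
6 | 2-(4-bromofuran-2-yl)acetic pivalic anhydride | CC(C)(C)C(=O)OC(=O)Cc1cc(Br)co1 | intermediate (not isolated)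
7 | (R)-4-benzyl-3-[2-(4-bromofuran-2-yl)acetyl]oxazolidin-2-one | O=C(Cc1cc(Br)co1)N1[C@H](Cc2ccccc2)COC1=O | intermediate
8 | syringaldehyde (4-hydroxy-3,5-dimethoxybenzaldehyde) | COc1cc(C=O)cc(OC)c1O | starting material
9 | benzyl 2-bromoethyl ether | BrCCOCc1ccccc1 | starting material
10 | 4-[2-(benzyloxy)ethoxy]-3,5-dimethoxybenzaldehyde | COc1cc(C=O)cc(OC)c1OCCOCc1ccccc1 | intermediate
11 | (R)-4-benzyl-3-[(2R,3R)-3-ArB-2-(4-bromofuran-2-yl)-3-(trimethylsilyloxy)propanoyl]oxazolidin-2-one | COc1cc(cc(OC)c1OCCOCc1ccccc1)[C@H](O[Si](C)(C)C)[C@@H](C(=O)N1[C@H](Cc2ccccc2)COC1=O)c1cc(Br)co1 | intermediate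
12 | (2R,3R)-3-ArB-2-(4-bromofuran-2-yl)-3-(trimethylsilyloxy)propan-1-ol | COc1cc(cc(OC)c1OCCOCc1ccccc1)[C@H](O[Si](C)(C)C)[C@@H](CO)c1cc(Br)co1 | intermediate (not isolated)
13 | (1R,2R)-1-ArB-2-(4-bromofuran-2-yl)propane-1,3-diol | COc1cc(cc(OC)c1OCCOCc1ccccc1)[C@H](O)[C@@H](CO)c1cc(Br)co1 | intermediate
14 | (1R,2R)-1-ArB-2-(4-bromofuran-2-yl)-3-(triisopropylsilyloxy)propan-1-ol | COc1cc(cc(OC)c1OCCOCc1ccccc1)[C@H](O)[C@@H](CO[Si](C(C)C)(C(C)C)C(C)C)c1cc(Br)co1 | intermediate
15 | allyl tert-butyldimethylsilyl ether | C=CCO[Si](C)(C)C(C)(C)C | starting material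
16 | (1R,2R)-1-ArB-2-{4-[3-(tert-butyldimethylsilyloxy)propyl]furan-2-yl}-3-(triisopropylsilyloxy)propan-1-ol | COc1cc(cc(OC)c1OCCOCc1ccccc1)[C@H](O)[C@@H](CO[Si](C(C)C)(C(C)C)C(C)C)c1cc(CCCO[Si](C)(C)C(C)(C)C)co1 | intermediate
17 | trichloroethylene | ClC=C(Cl)Cl | starting material
18 | (E)-1,2-dichlorovinyl ether of 16 at the C1 oxygen, (1R,2R) | COc1cc(cc(OC)c1OCCOCc1ccccc1)[C@H](O/C(Cl)=C\Cl)[C@@H](CO[Si](C(C)C)(C(C)C)C(C)C)c1cc(CCCO[Si](C)(C)C(C)(C)C)co1 | intermediate (not isolated)
19 | (1R,2R)-1-ArB-1-(ethynyloxy)-2-{4-[3-(tert-butyldimethylsilyloxy)propyl]furan-2-yl}-3-(triisopropylsilyloxy)propane | COc1cc(cc(OC)c1OCCOCc1ccccc1)[C@H](OC#C)[C@@H](CO[Si](C(C)C)(C(C)C)C(C)C)c1cc(CCCO[Si](C)(C)C(C)(C)C)co1 | intermediate (key-step precursor)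
20 | (2R,3R)-2-ArB-5-[3-(tert-butyldimethylsilyloxy)propyl]-3-[(triisopropylsilyloxy)methyl]-2,3-dihydrobenzofuran-7-ol (2,3-cis) | COc1cc(cc(OC)c1OCCOCc1ccccc1)[C@@H]1Oc2c(O)cc(CCCO[Si](C)(C)C(C)(C)C)cc2[C@@H]1CO[Si](C(C)C)(C(C)C)C(C)C | intermediate (key-step product)
21 | 7-methyl ether of 20 (ArB–DHB) | COc1cc(cc(OC)c1OCCOCc1ccccc1)[C@@H]1Oc2c(OC)cc(CCCO[Si](C)(C)C(C)(C)C)cc2[C@@H]1CO[Si](C(C)C)(C(C)C)C(C)C | intermediate
22 | 2-(4-DHB-2,6-dimethoxyphenoxy)ethanol | COc1cc(cc(OC)c1OCCO)[C@@H]1Oc2c(OC)cc(CCCO[Si](C)(C)C(C)(C)C)cc2[C@@H]1CO[Si](C(C)C)(C(C)C)C(C)C | intermediate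
23 | (4-DHB-2,6-dimethoxyphenoxy)acetic acid | COc1cc(cc(OC)c1OCC(=O)O)[C@@H]1Oc2c(OC)cc(CCCO[Si](C)(C)C(C)(C)C)cc2[C@@H]1CO[Si](C(C)C)(C(C)C)C(C)C | intermediate
24 | (4-DHB-2,6-dimethoxyphenoxy)acetic pivalic anhydride | COc1cc(cc(OC)c1OCC(=O)OC(=O)C(C)(C)C)[C@@H]1Oc2c(OC)cc(CCCO[Si](C)(C)C(C)(C)C)cc2[C@@H]1CO[Si](C(C)C)(C(C)C)C(C)C | intermediate (not isolated)
25 | (R)-4-benzyl-3-[(4-DHB-2,6-dimethoxyphenoxy)acetyl]oxazolidin-2-one | COc1cc(cc(OC)c1OCC(=O)N1[C@H](Cc2ccccc2)COC1=O)[C@@H]1Oc2c(OC)cc(CCCO[Si](C)(C)C(C)(C)C)cc2[C@@H]1CO[Si](C(C)C)(C(C)C)C(C)C | intermediate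
26 | vanillin | COc1cc(C=O)ccc1O | starting material
27 | 3-methoxy-4-(triisopropylsilyloxy)benzaldehyde | COc1cc(C=O)ccc1O[Si](C(C)C)(C(C)C)C(C)C | intermediate
28 | (R)-4-benzyl-3-{(2R,3S)-2-(4-DHB-2,6-dimethoxyphenoxy)-3-hydroxy-3-[3-methoxy-4-(triisopropylsilyloxy)phenyl]propanoyl}oxazolidin-2-one | COc1cc([C@H](O)[C@H](C(=O)N2[C@H](Cc3ccccc3)COC2=O)Oc2c(OC)cc([C@@H]3Oc4c(OC)cc(CCCO[Si](C)(C)C(C)(C)C)cc4[C@@H]3CO[Si](C(C)C)(C(C)C)C(C)C)cc2OC)ccc1O[Si](C(C)C)(C(C)C)C(C)C | intermediate
29 | (1S,2S)-2-(4-DHB-2,6-dimethoxyphenoxy)-1-[3-methoxy-4-(triisopropylsilyloxy)phenyl]propane-1,3-diol (threo) | COc1cc([C@H](O)[C@H](CO)Oc2c(OC)cc([C@@H]3Oc4c(OC)cc(CCCO[Si](C)(C)C(C)(C)C)cc4[C@@H]3CO[Si](C(C)C)(C(C)C)C(C)C)cc2OC)ccc1O[Si](C(C)C)(C(C)C)C(C)C | intermediate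
30 | (1S,2S)-3-(tert-butyldimethylsilyloxy)-2-(4-DHB-2,6-dimethoxyphenoxy)-1-[3-methoxy-4-(triisopropylsilyloxy)phenyl]propan-1-ol (threo) | COc1cc([C@H](O)[C@H](CO[Si](C)(C)C(C)(C)C)Oc2c(OC)cc([C@@H]3Oc4c(OC)cc(CCCO[Si](C)(C)C(C)(C)C)cc4[C@@H]3CO[Si](C(C)C)(C(C)C)C(C)C)cc2OC)ccc1O[Si](C(C)C)(C(C)C)C(C)C | intermediate
31 | (1R,2S) chloroacetate of the C1 epimer of 30 (erythro) | COc1cc([C@@H](OC(=O)CCl)[C@H](CO[Si](C)(C)C(C)(C)C)Oc2c(OC)cc([C@@H]3Oc4c(OC)cc(CCCO[Si](C)(C)C(C)(C)C)cc4[C@@H]3CO[Si](C(C)C)(C(C)C)C(C)C)cc2OC)ccc1O[Si](C(C)C)(C(C)C)C(C)C | intermediate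
32 | (1R,2S)-3-(tert-butyldimethylsilyloxy)-2-(4-DHB-2,6-dimethoxyphenoxy)-1-[3-methoxy-4-(triisopropylsilyloxy)phenyl]propan-1-ol (erythro) | COc1cc([C@@H](O)[C@H](CO[Si](C)(C)C(C)(C)C)Oc2c(OC)cc([C@@H]3Oc4c(OC)cc(CCCO[Si](C)(C)C(C)(C)C)cc4[C@@H]3CO[Si](C(C)C)(C(C)C)C(C)C)cc2OC)ccc1O[Si](C(C)C)(C(C)C)C(C)C | intermediate (not isolated)
33 | (1R,2S)-1-(4-hydroxy-3-methoxyphenyl)-2-{4-[(2R,3R)-3-(hydroxymethyl)-5-(3-hydroxypropyl)-7-methoxy-2,3-dihydrobenzofuran-2-yl]-2,6-dimethoxyphenoxy}propane-1,3-diol | COc1cc([C@@H](O)[C@H](CO)Oc2c(OC)cc([C@@H]3Oc4c(OC)cc(CCCO)cc4[C@@H]3CO)cc2OC)ccc1O | target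

**Step count and risk**
Total step count: 20 (steps 4 and 15 are one-step side branches). Longest linear sequence: 18 steps (1–3, 5–14, 16–20).

Steps most likely to fail:

1. Step 10. The gold-bound ynol ether may ionise at the benzylic C–O bond (erosion of the C2 configuration or fragmentation) or be hydrated before the furan attacks. The fallback makes the cis ring by a dirhodium carbenoid C–H insertion, a known cis-selective route to 2-aryl-2,3-dihydrobenzofuran-3-carboxylates; it sets out from 10 and comes back to the route at 21. NaBH4 reduces 10 to benzylic alcohol F1 and PBr3 gives bromide F2. Commercial (2-hydroxy-3-methoxyphenyl)acetic acid is esterified (MeOH, H2SO4) to methyl ester F3 and brominated para to the hydroxyl (NBS) to bromophenol F4. Alkylation of F4 with F2 (K2CO3, acetone) gives ether F5 and diazo transfer (p-ABSA, DBU) gives aryldiazoacetate F6. Rh2(S-PTTL)4 or its enantiomer, whichever delivers the (2R,3S) ester, in toluene at −60 °C then inserts the carbenoid into the benzylic C–H bond to give cis ester F7. DIBAL-H at −78 °C gives alcohol F8 without epimerising C3, TIPSCl gives silyl ether F9, and the coupling of step 8 with the 9-BBN adduct of 15 gives 21.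

2. Step 5. With the acidic furylacetyl imide the magnesium aldolate may equilibrate by retro-aldol before it is silylated, or the two enolate faces may be poorly distinguished, so that syn or the wrong anti isomer forms. The fallback sets out from 4 and comes back at 14. Acylation of (S)-4-benzyloxazolidin-2-one as in step 3 gives (S)-imide F10. A Bu2BOTf/i-Pr2NEt aldol with 10 gives syn adduct F11, with the furyl-bearing centre as required and the carbinol epimeric. LiBH4 gives syn diol F12 and TIPSCl gives silyl ether F13. A Mitsunobu reaction with 4-nitrobenzoic acid inverts the carbinol to 4-nitrobenzoate F14, and K2CO3 in MeOH gives 14.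

3. Step 19. The oxyphosphonium of the electron-rich benzylic carbinol may ionise (incomplete inversion) or eliminate to the enol ether. The fallback sets out from 30 and comes back at 32. Dess–Martin periodinane (NaHCO3, CH2Cl2) gives ketone F15. Zn(BH4)2 in Et2O at −20 °C, with zinc chelated between the carbonyl and the C8 aryl ether oxygen, should deliver hydride to give the erythro carbinol 32, which goes on through the fluoride stage of step 20.

**Further compounds**
F1 | step 10 | {4-[2-(benzyloxy)ethoxy]-3,5-dimethoxyphenyl}methanol | COc1cc(CO)cc(OC)c1OCCOCc1ccccc1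
F2 | step 10 | 2-[2-(benzyloxy)ethoxy]-5-(bromomethyl)-1,3-dimethoxybenzene | COc1cc(CBr)cc(OC)c1OCCOCc1ccccc1
F3 | step 10 | methyl (2-hydroxy-3-methoxyphenyl)acetate | COC(=O)Cc1cccc(OC)c1O
F4 | step 10 | methyl (5-bromo-2-hydroxy-3-methoxyphenyl)acetate | COC(=O)Cc1cc(Br)cc(OC)c1O
F5 | step 10 | methyl [5-bromo-2-({4-[2-(benzyloxy)ethoxy]-3,5-dimethoxybenzyl}oxy)-3-methoxyphenyl]acetate | COC(=O)Cc1cc(Br)cc(OC)c1OCc1cc(OC)c(OCCOCc2ccccc2)c(OC)c1
F6 | step 10 | methyl 2-diazo-2-[5-bromo-2-({4-[2-(benzyloxy)ethoxy]-3,5-dimethoxybenzyl}oxy)-3-methoxyphenyl]acetate | COC(=O)C(=[N+]=[N-])c1cc(Br)cc(OC)c1OCc1cc(OC)c(OCCOCc2ccccc2)c(OC)c1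
F7 | step 10 | methyl (2R,3S)-2-ArB-5-bromo-7-methoxy-2,3-dihydrobenzofuran-3-carboxylate (2,3-cis) | COc1cc(cc(OC)c1OCCOCc1ccccc1)[C@@H]1Oc2c(OC)cc(Br)cc2[C@@H]1C(=O)OC
F8 | step 10 | [(2R,3R)-2-ArB-5-bromo-7-methoxy-2,3-dihydrobenzofuran-3-yl]methanol | COc1cc(cc(OC)c1OCCOCc1ccccc1)[C@@H]1Oc2c(OC)cc(Br)cc2[C@@H]1CO
F9 | step 10 | triisopropylsilyl ether of F8 | COc1cc(cc(OC)c1OCCOCc1ccccc1)[C@@H]1Oc2c(OC)cc(Br)cc2[C@@H]1CO[Si](C(C)C)(C(C)C)C(C)C
F10 | step 5 | (S)-4-benzyl-3-[2-(4-bromofuran-2-yl)acetyl]oxazolidin-2-one | O=C(Cc1cc(Br)co1)N1[C@@H](Cc2ccccc2)COC1=O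
F11 | step 5 | (S)-4-benzyl-3-[(2R,3S)-3-ArB-2-(4-bromofuran-2-yl)-3-hydroxypropanoyl]oxazolidin-2-one | COc1cc(cc(OC)c1OCCOCc1ccccc1)[C@@H](O)[C@@H](C(=O)N1[C@@H](Cc2ccccc2)COC1=O)c1cc(Br)co1
F12 | step 5 | (1S,2R)-1-ArB-2-(4-bromofuran-2-yl)propane-1,3-diol | COc1cc(cc(OC)c1OCCOCc1ccccc1)[C@@H](O)[C@@H](CO)c1cc(Br)co1
F13 | step 5 | (1S,2R)-1-ArB-2-(4-bromofuran-2-yl)-3-(triisopropylsilyloxy)propan-1-ol | COc1cc(cc(OC)c1OCCOCc1ccccc1)[C@@H](O)[C@@H](CO[Si](C(C)C)(C(C)C)C(C)C)c1cc(Br)co1
F14 | step 5 | (1R,2R)-1-ArB-2-(4-bromofuran-2-yl)-3-(triisopropylsilyloxy)propyl 4-nitrobenzoate | COc1cc(cc(OC)c1OCCOCc1ccccc1)[C@H](OC(=O)c1ccc(cc1)[N+](=O)[O-])[C@@H](CO[Si](C(C)C)(C(C)C)C(C)C)c1cc(Br)co1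
F15 | step 19 | (S)-3-(tert-butyldimethylsilyloxy)-2-(4-DHB-2,6-dimethoxyphenoxy)-1-[3-methoxy-4-(triisopropylsilyloxy)phenyl]propan-1-one | COc1cc(C(=O)[C@H](CO[Si](C)(C)C(C)(C)C)Oc2c(OC)cc([C@@H]3Oc4c(OC)cc(CCCO[Si](C)(C)C(C)(C)C)cc4[C@@H]3CO[Si](C(C)C)(C(C)C)C(C)C)cc2OC)ccc1O[Si](C(C)C)(C(C)C)C(C)C
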